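Retrosynthesis: (a) remove the benzyl group from O3′. (b) Cut C2–C3 of ring C, which leads back to the isomeric cyclic vinyl acetal, a 2-aryl-4-methylidene-4H-1,3-benzodioxine. (c) Cut its exocyclic C4=CH2 back to a lactone C=O. (d) Cut the two C2–O bonds of the acetal, which gives 2-hydroxy-3,4-dimethoxybenzoic acid (ring A) and O-protected 3-hydroxy-4,5-dimethoxybenzaldehyde (ring B).
Enabling feature: C2 bears O1 and the electron-rich ring B (4′-OMe para to C2), so it is a latent aryl-stabilised oxocarbenium carbon at the aldehyde level. C3–C4(=O) is a latent enol, and the salicyl unit O1–C8a–C4a–C4 of ring A holds both ends in reach for a six-membered closure.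
Forward order: rings A and B are bought, and a temporary 1,3-dioxine ring joins them at C2. Methylenation brings in C3, and an acid-catalysed shift of C2 from O3 to C3 opens the temporary ring, closes ring C and unveils the C4 ketone. Hydrogenolysis then frees the phenol.
Stereochemistry: C2 (S), the only stereocentre, is set in the ring closure by a chiral counter-anion. The racemic acetal centre of the precursor is erased on ionisation (enantioconvergent), and the neutral last step does not touch C2.

Key step: step 4

Assumption: the sense of induction of the chiral acid cannot be predicted with certainty, so a first run shows which of its two commercially available enantiomers gives the (2S) series, and that one is used.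

Step 1
Reactants: 1 3-hydroxy-4,5-dimethoxybenzaldehyde
Product: 2 3-(benzyloxy)-4,5-dimethoxybenzaldehyde
Conditions: BnBr, K2CO3, DMF, rt
Reagents that add atoms: benzyl bromide BrCc1ccccc1
Why: Williamson ether synthesis on the only acidic OH; the benzyl group masks the phenol against the silicon, titanium and acid reagents of steps 2 to 4 and can be removed under neutral conditions at the end.

Step 2
Reactants: 2 3-(benzyloxy)-4,5-dimethoxybenzaldehyde; 3 2-hydroxy-3,4-dimethoxybenzoic acid
Product: 5 rac-2-[3-(benzyloxy)-4,5-dimethoxyphenyl]-7,8-dimethoxy-4H-1,3-benzodioxin-4-one, via bis-silyl salicylate 4 (not isolated)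
Conditions: 3, HMDS, THF, rt; solvent exchange to CH2Cl2; 2, TMSOTf (20 mol %), −78 to −20 °C; pyridine quench
Reagents that add atoms: hexamethyldisilazane C[Si](C)(C)N[Si](C)(C)C (its Me3Si groups stand in 4 only)
Why: Silicon-driven acetalisation (the union stage of the Petasis–Ferrier tactic): TMSOTf activates the aldehyde, the silyl ester and the aryl silyl ether add in turn, and the strong Si–O bond of the disiloxane drives ring closure at a temperature at which the electron-rich acid cannot decarboxylate; the acetal carbon (the later C2) forms racemic, which is harmless because step 4 erases it.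

Step 3
Reactants: 5 rac-2-[3-(benzyloxy)-4,5-dimethoxyphenyl]-7,8-dimethoxy-4H-1,3-benzodioxin-4-one
Product: 6 rac-2-[3-(benzyloxy)-4,5-dimethoxyphenyl]-7,8-dimethoxy-4-methylidene-4H-1,3-benzodioxine
Conditions: Cp2TiMe2 (2.5 equiv), toluene/THF, 65 °C, dark; filtration through basic Al2O3 (Et3N-washed)
Reagents that add atoms: dimethyltitanocene Cp2TiMe2 [CH3-].[CH3-].[cH-]1cccc1.[cH-]1cccc1.[Ti+4]
Why: Petasis methylenation: Cp2Ti=CH2, formed by loss of methane, exchanges the lactone C=O for C=CH2 by [2+2] cycloaddition and cycloreversion under non-acidic conditions that spare the acetal, as established for 1,3-dioxan-4-ones and for aryl esters; the new CH2 is the later C3.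

Step 4
Reactants: 6 rac-2-[3-(benzyloxy)-4,5-dimethoxyphenyl]-7,8-dimethoxy-4-methylidene-4H-1,3-benzodioxine
Product: 8 (2S)-2-[3-(benzyloxy)-4,5-dimethoxyphenyl]-7,8-dimethoxy-2,3-dihydro-4H-chromen-4-one, via oxocarbenium enol cation 7 (not isolated)
Conditions: 3,3′-bis(2,4,6-triisopropylphenyl)-1,1′-binaphthyl-2,2′-diyl N-triflylphosphoramide (5 mol %, one enantiomer, chosen to deliver 2S), 5 Å MS, toluene (0.02 M), −40 °C; Et3N quench at −40 °C
Reagents that add atoms: none
Why: Proposed new method: the chiral acid protonates the vinyl acetal of racemic 6, the C2–O3 bond ionises and the (E)-oxocarbenium ion C2=O1, stabilised by ring B through its 4′-methoxy group, stays tied through ring A to the enol C4(OH)=C3H2 and paired with the chiral anion (7), so the old acetal centre is erased and both enantiomers of 6 converge on one intermediate. Enol carbon C3 then attacks C2 and the anion takes back the enol proton, which gives ketone 8 and frees the catalyst, in sum a 1,3 shift of C2 from O3 to C3. The closest known reaction types are the Petasis–Ferrier rearrangement of 4-methylidene-1,3-dioxanes to tetrahydropyran-4-ones with Me2AlCl and the enantioconvergent aza-Petasis–Ferrier rearrangement of racemic hemiaminal vinyl ethers with chiral phosphoric acids, but neither has been shown for a benzo-fused vinyl acetal or for an oxocarbenium ion under control of a chiral anion. Ring C closes in the 6-(enolendo)-endo-trig mode through a half-chair with ring B pseudo-equatorial, helped by the C8 methoxy group, which turns the O1–C2 bond out of the plane of ring A and so places C2 over C3. C2, the only new stereocentre, is controlled by the anion, which binds the enol O–H by a hydrogen bond and the cationic C2–H by an ion-pair contact between its two triisopropylphenyl walls and thus leaves one face of C2 open to C3. The step needs C- over O-attack, ionisation at a temperature at which no unselective background runs and no later opening of ring C: O-attack only returns 6, the electron-rich ring B allows ionisation at −40 °C, and the conjugated aryl ketone formed makes the C–C closure irreversible while the cold Et3N quench removes the acid before ring C can reopen.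

Step 5
Reactants: 8 (2S)-2-[3-(benzyloxy)-4,5-dimethoxyphenyl]-7,8-dimethoxy-2,3-dihydro-4H-chromen-4-one
Product: 9 (2S)-2-(3-hydroxy-4,5-dimethoxyphenyl)-7,8-dimethoxy-2,3-dihydro-4H-chromen-4-one
Conditions: H2 (1 atm), Pd/C (10 %), EtOAc, rt, stopped at full conversion
Reagents that add atoms: none
Why: Catalytic hydrogenolysis of the primary benzyl aryl ether should be much faster than that of the hindered, secondary, cyclic C2–O1 bond, and with neither acid nor base present ring C cannot open by a retro-oxa-Michael reaction, so C2 keeps its configuration.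

Compound list
1 | 3-hydroxy-4,5-dimethoxybenzaldehyde | COc1cc(C=O)cc(O)c1OC | starting material
2 | 3-(benzyloxy)-4,5-dimethoxybenzaldehyde | COc1cc(C=O)cc(OCc2ccccc2)c1OC | intermediate
3 | 2-hydroxy-3,4-dimethoxybenzoic acid | COc1ccc(C(=O)O)c(O)c1OC | starting material
4 | trimethylsilyl 3,4-dimethoxy-2-[(trimethylsilyl)oxy]benzoate (not isolated) | COc1ccc(C(=O)O[Si](C)(C)C)c(O[Si](C)(C)C)c1OC | intermediate
5 | rac-2-[3-(benzyloxy)-4,5-dimethoxyphenyl]-7,8-dimethoxy-4H-1,3-benzodioxin-4-one | COc1cc(C2OC(=O)c3ccc(OC)c(OC)c3O2)cc(OCc2ccccc2)c1OC | intermediate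
6 | rac-2-[3-(benzyloxy)-4,5-dimethoxyphenyl]-7,8-dimethoxy-4-methylidene-4H-1,3-benzodioxine | COc1cc(C2OC(=C)c3ccc(OC)c(OC)c3O2)cc(OCc2ccccc2)c1OC | intermediate
7 | (E)-{[3-(benzyloxy)-4,5-dimethoxyphenyl]methylidene}[6-(1-hydroxyethenyl)-2,3-dimethoxyphenyl]oxonium, cation of the ion pair with the catalyst anion (not isolated) | COc1ccc(C(O)=C)c(/[O+]=C/c2cc(OC)c(OC)c(OCc3ccccc3)c2)c1OC | intermediate
8 | (2S)-2-[3-(benzyloxy)-4,5-dimethoxyphenyl]-7,8-dimethoxy-2,3-dihydro-4H-chromen-4-one | COc1cc([C@@H]2CC(=O)c3ccc(OC)c(OC)c3O2)cc(OCc2ccccc2)c1OC | intermediate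
9 | (2S)-2-(3-hydroxy-4,5-dimethoxyphenyl)-7,8-dimethoxy-2,3-dihydro-4H-chromen-4-one | COc1cc([C@@H]2CC(=O)c3ccc(OC)c(OC)c3O2)cc(O)c1OC | target

Total step count: 5. Longest linear sequence: 5 steps (1 → 2 → 5 → 6 → 8 → 9).

Steps most likely to fail

**Step 4.**
- Risk: poor facial selectivity in the ion pair, or an unselective background rearrangement started by traces of achiral acid.
- Fallback: known chemistry that closes ring C at O1–C2 instead. It sets out from 3 and 2 and comes back at 8.
- Fischer esterification of 3 (MeOH, cat. H2SO4, reflux) gives methyl 2-hydroxy-3,4-dimethoxybenzoate F1.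
- Crossed Claisen condensation of F1 with the lithium enolate of tert-butyl acetate (LiN(iPr)2, excess, THF, −78 to 0 °C) gives tert-butyl 3-(2-hydroxy-3,4-dimethoxyphenyl)-3-oxopropanoate F2.
- Knoevenagel condensation of F2 with 2 (piperidine, AcOH, 4 Å MS, toluene, rt) gives tert-butyl 2-{[3-(benzyloxy)-4,5-dimethoxyphenyl]methylidene}-3-(2-hydroxy-3,4-dimethoxyphenyl)-3-oxopropanoate F3.
- A bifunctional cinchona thiourea (10 mol %, toluene, −25 °C) closes the ring by enantioselective intramolecular oxa-Michael addition. The quinine- or quinidine-derived pseudoenantiomer that leads to the (2S) series is used. The product is tert-butyl (2S,3R)-2-[3-(benzyloxy)-4,5-dimethoxyphenyl]-7,8-dimethoxy-4-oxochromane-3-carboxylate F4.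
- TsOH in toluene at 80 °C then removes the ester group by dealkylation and decarboxylation and gives 8.

**Step 3.**
- Risk: premature ionisation or hydrolysis of the acid-labile vinyl acetal during work-up or on titanium residues, which would take away the substrate of the asymmetric step.
- Fallback: the stereocentre comes from a resolution and not from the ring closure. It sets out from 5 and comes back at 8.
- The methylenation is run as before, but the crude solution is not worked up. After solvent exchange it is treated with Me2AlCl (CH2Cl2, −78 °C to rt), the classical achiral Petasis–Ferrier rearrangement. This should give racemic 2-[3-(benzyloxy)-4,5-dimethoxyphenyl]-7,8-dimethoxy-2,3-dihydro-4H-chromen-4-one F5.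
- F5 is resolved kinetically by asymmetric transfer hydrogenation, a reaction type established for racemic flavanones (Cp*RhCl[(R,R)-TsDPEN] or its antipode, HCO2H/Et3N, EtOAc, rt, stopped near half conversion).
- The (2R) ketone is reduced to (2R,4R)-2-[3-(benzyloxy)-4,5-dimethoxyphenyl]-7,8-dimethoxy-3,4-dihydro-2H-chromen-4-ol F6. Unreacted 8 is separated by chromatography.

**Step 2.**
- Risk: incomplete ring closure, because the hindered and weakly nucleophilic aryl silyl ether is slow to attack the stabilised cation from the electron-rich aldehyde. Hydrolysis of the acylal during isolation is a second risk.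
- Fallback: thermodynamic acylal exchange in place of the silicon-driven kinetic condensation. It sets out from 2 and comes back at 5.
- Ac2O with cat. H2SO4 at 0 °C converts 2 into [3-(benzyloxy)-4,5-dimethoxyphenyl]methanediyl diacetate F7.
- F7 is exchanged with 3 (cat. TsOH, toluene, 45 °C, reduced pressure to distil off the volatile exchange product) to give 5.

Further compounds
F1 | step 4 | methyl 2-hydroxy-3,4-dimethoxybenzoate | COC(=O)c1ccc(OC)c(OC)c1O
F2 | step 4 | tert-butyl 3-(2-hydroxy-3,4-dimethoxyphenyl)-3-oxopropanoate | COc1ccc(C(=O)CC(=O)OC(C)(C)C)c(O)c1OC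
F3 | step 4 | tert-butyl 2-{[3-(benzyloxy)-4,5-dimethoxyphenyl]methylidene}-3-(2-hydroxy-3,4-dimethoxyphenyl)-3-oxopropanoate (alkene geometry not fixed) | COc1ccc(C(=O)C(=Cc2cc(OC)c(OC)c(OCc3ccccc3)c2)C(=O)OC(C)(C)C)c(O)c1OC
F4 | step 4 | tert-butyl (2S,3R)-2-[3-(benzyloxy)-4,5-dimethoxyphenyl]-7,8-dimethoxy-4-oxochromane-3-carboxylate | COc1cc([C@@H]2[C@@H](C(=O)OC(C)(C)C)C(=O)c3ccc(OC)c(OC)c3O2)cc(OCc2ccccc2)c1OC
F5 | step 3 | rac-2-[3-(benzyloxy)-4,5-dimethoxyphenyl]-7,8-dimethoxy-2,3-dihydro-4H-chromen-4-one | COc1cc(C2CC(=O)c3ccc(OC)c(OC)c3O2)cc(OCc2ccccc2)c1OC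
F6 | step 3 | (2R,4R)-2-[3-(benzyloxy)-4,5-dimethoxyphenyl]-7,8-dimethoxy-3,4-dihydro-2H-chromen-4-ol | COc1cc([C@H]2C[C@@H](O)c3ccc(OC)c(OC)c3O2)cc(OCc2ccccc2)c1OC
F7 | step 2 | [3-(benzyloxy)-4,5-dimethoxyphenyl]methanediyl diacetate | CC(=O)OC(OC(C)=O)c1cc(OC)c(OC)c(OCc2ccccc2)c1
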